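**Plan**

- Retrosynthetic cuts, in order: the aryl C(=O)–C3 bond; the CH2–CH= bond of the C7 geranyl chain, leaving a C7 methylene; then C3–C4 and C5–C9 together, which opens both rings to one acyclic keto diester; finally C5–C6, C1–prenyl, C1–C2 and C7–C8 of the chain.
- Enabling feature: C9 and C4 are acyl carbons. With C1 (prenyl bridgehead) carrying the C9 ester and the acetyl group C2–C3, and C5 carrying the C4 ester, attack of C5 on C9 closes ring A (C1–C9–C5–C6–C7–C8) and attack of C3 on C4 closes ring B (C1–C2–C3–C4–C5–C9), as long as C7 stays an sp2 methylene.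
- Forward order: the chain is joined at C7–C8 (conjugate addition), C1–C2 (aldol), C1–prenyl (alkylation) and C5–C6 (malonate alkylation); ring A and then ring B form in one flask; the C7 chain and the C3 aroyl group follow.
- Stereochemistry: an auxiliary-controlled aldol fixes the C2 carbinol, which relays to quaternary C1 in a chelate-controlled alkylation and is then oxidised away; C1 dictates C5 through the bridging requirement; C7 comes from exo-face hydroboration; the E-alkenes come from geranyl bromide and a syn carboalumination.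

Key step: step 13

Remark: TBS = tert-butyldimethylsilyl; C1–C9 refer to the bicyclo[3.3.1]nonane numbering of the target throughout, also in open-chain compounds.
Assumption: O-methylation in step 14 is drawn at the C4 oxygen (remote from the C8 gem-dimethyl group); the C2-O regioisomer would react in the same way in steps 16, 19 and 20 and give the same triketone.

**Route**

Step 1
Reactants: 1 2-bromoprop-2-en-1-ol
Product: 2 [(2-bromoprop-2-en-1-yl)oxy](tert-butyl)dimethylsilane
Conditions: TBSCl, imidazole, CH2Cl2, 0 °C → rt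
Reagents that add atoms: tert-butyl(chloro)dimethylsilane, CC(C)(C)[Si](C)(C)Cl
Why: Imidazole-promoted O-silylation of a primary allylic alcohol is routine and leaves the vinyl bromide untouched.

Step 2
Reactants: 3 (4R)-4-benzyl-1,3-oxazolidin-2-one; 4 3-methylbut-2-enoyl chloride
Product: 6 (4R)-4-benzyl-3-(3-methylbut-2-enoyl)-1,3-oxazolidin-2-one, via N-lithio oxazolidinone 5 (not isolated)
Conditions: n-BuLi, THF, −78 °C; then 4, −78 → 0 °C
Reagents that add atoms: none
Why: N-acylation of the lithiated oxazolidinone with an acid chloride is the standard entry to N-enoyl imides, and working without an amine base avoids deconjugation of the enoyl unit through a vinylketene.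

Step 3
Reactants: 2 [(2-bromoprop-2-en-1-yl)oxy](tert-butyl)dimethylsilane; 6 (4R)-4-benzyl-3-(3-methylbut-2-enoyl)-1,3-oxazolidin-2-one
Product: 9 (4R)-4-benzyl-3-[4-({[tert-butyl(dimethyl)silyl]oxy}methyl)-3,3-dimethylpent-4-enoyl]-1,3-oxazolidin-2-one, via vinyllithium 7 (not isolated), via vinylmagnesium bromide 8 (not isolated)
Conditions: 2, t-BuLi (2 equiv), Et2O, −78 °C; MgBr2·OEt2; then CuBr·SMe2 (20 mol %), 6, THF, −40 → −10 °C; aq. NH4Cl
Reagents that add atoms: none
Why: Bromine–lithium exchange, transmetalation to magnesium and copper-catalysed 1,4-addition of the alkenyl Grignard reagent to the β,β-disubstituted N-enoyl imide is established chemistry for a quaternary CMe2 carbon (C8) next to an imide, and it creates the C7–C8 bond without a stereocentre.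

Step 4
Reactants: 9 (4R)-4-benzyl-3-[4-({[tert-butyl(dimethyl)silyl]oxy}methyl)-3,3-dimethylpent-4-enoyl]-1,3-oxazolidin-2-one; 10 acetaldehyde
Product: 12 (4R)-4-benzyl-3-[(2R,3S)-2-{3-[(TBS-oxy)methyl]-2-methylbut-3-en-2-yl}-3-hydroxybutanoyl]-1,3-oxazolidin-2-one, via boron enolate 11 (not isolated)
Conditions: n-Bu2BOTf, i-Pr2NEt, CH2Cl2, 0 °C; 10, −78 → 0 °C; pH 7 buffer, MeOH, H2O2
Reagents that add atoms: none
Why: Evans syn-aldol reaction, in which the (Z)-boron enolate reacts through a Zimmerman–Traxler chair on the face away from the benzyl group, which should fix the carbinol carbon (future C2) as S; the α-centre formed with it is erased in step 7.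

Step 5
Reactants: 12 (4R)-4-benzyl-3-[(2R,3S)-2-{3-[(TBS-oxy)methyl]-2-methylbut-3-en-2-yl}-3-hydroxybutanoyl]-1,3-oxazolidin-2-one
Product: 14 (2R,3S)-2-{3-[(TBS-oxy)methyl]-2-methylbut-3-en-2-yl}-3-hydroxybutanoic acid, via peroxy acid 13 (not isolated)
Conditions: LiOH, H2O2, THF/H2O, 0 °C; aq. Na2SO3; aq. HCl to pH 3
Reagents that add atoms: hydrogen peroxide, OO
Why: Hydroperoxide cleavage of the imide attacks the exocyclic carbonyl selectively even when it is hindered, and sulfite reduces the peroxy acid without touching the alkene, the silyl ether or the carbinol.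

Step 6
Reactants: 14 (2R,3S)-2-{3-[(TBS-oxy)methyl]-2-methylbut-3-en-2-yl}-3-hydroxybutanoic acid
Product: 15 methyl (2R,3S)-2-{3-[(TBS-oxy)methyl]-2-methylbut-3-en-2-yl}-3-hydroxybutanoate
Conditions: TMSCHN2, MeOH/toluene, 0 °C
Reagents that add atoms: (trimethylsilyl)diazomethane, C[Si](C)(C)C=[N+]=[N-]
Why: Esterification with a diazomethane equivalent is neutral and should leave the β-hydroxy group and the silyl ether alone.

Step 7
Reactants: 15 methyl (2R,3S)-2-{3-[(TBS-oxy)methyl]-2-methylbut-3-en-2-yl}-3-hydroxybutanoate; 16 1-bromo-3-methylbut-2-ene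
Product: 18 methyl (2R,3S)-2-{3-[(TBS-oxy)methyl]-2-methylbut-3-en-2-yl}-3-hydroxy-2-(3-methylbut-2-en-1-yl)butanoate, via dilithium dianion 17 (not isolated)
Conditions: LDA (2.3 equiv), THF, −78 → −20 °C; DMPU, 16, −78 → 0 °C; aq. NH4Cl
Reagents that add atoms: none
Why: Fráter–Seebach alkylation, in which the lithium-chelated alkoxide–enolate takes the allylic bromide on the face anti to the carbinol methyl group, a mode known for second alkylations that give quaternary centres, and this should set C1 as R, the configuration of the target.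

Step 8
Reactants: 18 methyl (2R,3S)-2-{3-[(TBS-oxy)methyl]-2-methylbut-3-en-2-yl}-3-hydroxy-2-(3-methylbut-2-en-1-yl)butanoate
Product: 19 methyl (2R)-2-acetyl-4-[(TBS-oxy)methyl]-3,3-dimethyl-2-(3-methylbut-2-en-1-yl)pent-4-enoate
Conditions: Dess–Martin periodinane, CH2Cl2, 0 °C → rt
Reagents that add atoms: none
Why: Dess–Martin oxidation of the hindered secondary alcohol under near-neutral conditions should give the methyl ketone (C2, C3) without retro-aldol cleavage, and C1 has no hydrogen and cannot epimerise.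

Step 9
Reactants: 19 methyl (2R)-2-acetyl-4-[(TBS-oxy)methyl]-3,3-dimethyl-2-(3-methylbut-2-en-1-yl)pent-4-enoate
Product: 20 methyl (2R)-2-acetyl-4-(bromomethyl)-3,3-dimethyl-2-(3-methylbut-2-en-1-yl)pent-4-enoate
Conditions: Ph3PBr2, CH2Cl2, 0 °C → rt
Reagents that add atoms: dibromo(triphenyl)phosphorane, BrP(Br)(c1ccccc1)(c1ccccc1)c1ccccc1
Why: Direct silyl ether to bromide exchange through an alkoxyphosphonium bromide is known for tert-butyldimethylsilyl ethers and avoids a free δ-hydroxy keto ester, which would close to a lactone or lactol.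

Step 10
Reactants: 21 methyl prop-2-en-1-yl propanedioate; 22 (2E)-1-bromo-3,7-dimethylocta-2,6-diene (geranyl bromide)
Product: 23 1-methyl 3-prop-2-en-1-yl 2-[(2E)-3,7-dimethylocta-2,6-dien-1-yl]propanedioate
Conditions: K2CO3, DMF, rt (21 in excess)
Reagents that add atoms: none
Why: Malonate monoalkylation with an allylic bromide (SN2) under mild carbonate conditions, with the malonate in excess to limit dialkylation and the E-alkene untouched.

Step 11
Reactants: 20 methyl (2R)-2-acetyl-4-(bromomethyl)-3,3-dimethyl-2-(3-methylbut-2-en-1-yl)pent-4-enoate; 23 1-methyl 3-prop-2-en-1-yl 2-[(2E)-3,7-dimethylocta-2,6-dien-1-yl]propanedioate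
Product: 25 dimethyl (2R)-2-acetyl-6-[(allyloxy)carbonyl]-6-[(2E)-3,7-dimethylocta-2,6-dien-1-yl]-3,3-dimethyl-4-methylidene-2-(3-methylbut-2-en-1-yl)heptanedioate, via sodium malonate 24 (not isolated)
Conditions: 23, NaH, THF/DMF, 0 °C; then 20, 0 → 40 °C
Reagents that add atoms: none
Why: SN2 alkylation of a stabilised malonate anion forms the C5–C6 bond, and this anion is too weakly basic to enolise the methyl ketone, whereas a plain ester enolate would do so and let C3 cyclise onto the bromide.

Step 12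
Reactants: 25 dimethyl (2R)-2-acetyl-6-[(allyloxy)carbonyl]-6-[(2E)-3,7-dimethylocta-2,6-dien-1-yl]-3,3-dimethyl-4-methylidene-2-(3-methylbut-2-en-1-yl)heptanedioate
Product: 27 dimethyl (2R)-2-acetyl-6-[(2E)-3,7-dimethylocta-2,6-dien-1-yl]-3,3-dimethyl-4-methylidene-2-(3-methylbut-2-en-1-yl)heptanedioate (both C5 epimers), via malonic half-acid 26 (not isolated)
Conditions: Pd(PPh3)4 (5 mol %), morpholine, THF, rt; aq. citric acid wash; then DMSO, 130 °C
Reagents that add atoms: none
Why: Tsuji–Trost deallylation (zerovalent palladium ionises only the allyl ester and morpholine traps the π-allyl unit) followed by thermal decarboxylation of the disubstituted malonic half-acid gives the C5–H ester as both epimers, which is harmless because C5 becomes an enolate in step 13.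

Step 13
Reactants: 27 dimethyl (2R)-2-acetyl-6-[(2E)-3,7-dimethylocta-2,6-dien-1-yl]-3,3-dimethyl-4-methylidene-2-(3-methylbut-2-en-1-yl)heptanedioate
Product: 29 4-hydroxy-5-[(2E)-3,7-dimethylocta-2,6-dien-1-yl]-8,8-dimethyl-7-methylidene-1-(3-methylbut-2-en-1-yl)bicyclo[3.3.1]non-3-ene-2,9-dione (C1 and C5 as in the target), via monocyclic keto ester 28 (not isolated)
Conditions: KOt-Bu (3.5 equiv), THF, 0 °C → rt; aq. HCl
Reagents that add atoms: none
Why: Proposed new method: KOt-Bu reversibly forms the C5 ester enolate, which attacks the C9 ester on C1 (Dieckmann condensation, 6-(enolexo)-exo-trig, ring A), and in the monocyclic keto ester 28 the C3 methyl ketone enolate then attacks the C4 ester (Claisen condensation, 6-(enolendo)-exo-trig, ring B), after which the trione leaves all equilibria as its delocalised C2–C3–C4 enolate. The closest known reaction is the base-mediated Claisen closure of 2-acetyl-6-alkoxycarbonylcyclohexanones to bicyclo[3.3.1]nonane-2,4,9-triones, here preceded in the same flask by the Dieckmann step that makes such a cyclohexanone. The only new stereocentre, C5, is controlled by C1, because ring B can form only when the C4 ester is cis to the acetyl group, the cis transition state is also the one that places two acyl groups and not two alkyl chains 1,3-diaxial, and the trans isomer has no other outlet than retro-Dieckmann return to the open chain. The step needs C1 to keep its configuration and the acetyl group to survive alkoxide: C1 has no hydrogen, and under excess KOt-Bu the acetyl group rests as its C3 enolate, which shields C2 from methoxide and makes C1 a poor leaving group, so that any reopening at C9 should expel C5 and not C1. The C7 methylene keeps a third stereocentre out of the cyclisation and flattens ring A in the folded chain.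

Step 14
Reactants: 29 4-hydroxy-5-[(2E)-3,7-dimethylocta-2,6-dien-1-yl]-8,8-dimethyl-7-methylidene-1-(3-methylbut-2-en-1-yl)bicyclo[3.3.1]non-3-ene-2,9-dione
Product: 30 5-[(2E)-3,7-dimethylocta-2,6-dien-1-yl]-4-methoxy-8,8-dimethyl-7-methylidene-1-(3-methylbut-2-en-1-yl)bicyclo[3.3.1]non-3-ene-2,9-dione
Conditions: TMSCHN2, MeOH/toluene, 0 °C → rt
Reagents that add atoms: (trimethylsilyl)diazomethane, C[Si](C)(C)C=[N+]=[N-]
Why: O-methylation of the vinylogous acid with a diazomethane equivalent masks the acidic enol before borane and organolithium chemistry, as is usual for bicyclo[3.3.1]nonane triones.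

Step 15
Reactants: 31 6-methylhept-5-en-1-yne
Product: 33 (1E)-1-iodo-2,6-dimethylhepta-1,5-diene, via alkenylalane 32 (not isolated)
Conditions: Me3Al, Cp2ZrCl2 (20 mol %), CH2Cl2, 0 °C → rt; then I2, THF, −30 → 0 °C
Reagents that add atoms: trimethylaluminium, C[Al](C)C; iodine, [I][I]
Why: Negishi carboalumination adds methyl and aluminium syn across the terminal alkyne and iodinolysis proceeds with retention, which should give the E-alkenyl iodide while the trisubstituted alkene stays inert.

Step 16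
Reactants: 30 5-[(2E)-3,7-dimethylocta-2,6-dien-1-yl]-4-methoxy-8,8-dimethyl-7-methylidene-1-(3-methylbut-2-en-1-yl)bicyclo[3.3.1]non-3-ene-2,9-dione; 33 (1E)-1-iodo-2,6-dimethylhepta-1,5-diene
Product: 35 5,7-bis[(2E)-3,7-dimethylocta-2,6-dien-1-yl]-4-methoxy-8,8-dimethyl-1-(3-methylbut-2-en-1-yl)bicyclo[3.3.1]non-3-ene-2,9-dione (C7 chain endo), via B-alkyl-9-BBN 34 (not isolated)
Conditions: 9-BBN, THF, 0 °C → rt; then 33, Pd(dppf)Cl2 (5 mol %), AsPh3, Cs2CO3, DMF/H2O, rt
Reagents that add atoms: none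
Why: Hydroboration followed by B-alkyl Suzuki–Miyaura coupling, in which 9-BBN selects the 1,1-disubstituted C7 methylene over the trisubstituted alkenes and adds from the exo face (away from the C2–C4 bridge), so that hydrogen goes to C7, the CH2–boron arm ends up endo and sets C7, and the coupling completes the geranyl chain with retention of the E geometry.

Step 17
Reactants: 36 3,4-dihydroxybenzoic acid
Product: 37 tert-butyl(dimethyl)silyl 3,4-bis{[tert-butyl(dimethyl)silyl]oxy}benzoate
Conditions: TBSCl (3.5 equiv), imidazole, DMF, rt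
Reagents that add atoms: tert-butyl(chloro)dimethylsilane, CC(C)(C)[Si](C)(C)Cl
Why: Exhaustive silylation protects the catechol and turns the acid into a silyl ester, which is a latent acid chloride.

Step 18
Reactants: 37 tert-butyl(dimethyl)silyl 3,4-bis{[tert-butyl(dimethyl)silyl]oxy}benzoate
Product: 38 3,4-bis{[tert-butyl(dimethyl)silyl]oxy}benzoyl chloride
Conditions: (COCl)2, DMF (cat.), CH2Cl2, 0 °C → rt
Reagents that add atoms: oxalyl chloride, O=C(Cl)C(Cl)=O
Why: Vilsmeier-type activation converts silyl esters directly into acid chlorides under neutral conditions, so the aryl silyl ethers should survive.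

Step 19
Reactants: 35 5,7-bis[(2E)-3,7-dimethylocta-2,6-dien-1-yl]-4-methoxy-8,8-dimethyl-1-(3-methylbut-2-en-1-yl)bicyclo[3.3.1]non-3-ene-2,9-dione; 38 3,4-bis{[tert-butyl(dimethyl)silyl]oxy}benzoyl chloride
Product: 40 3-(3,4-bis{[tert-butyl(dimethyl)silyl]oxy}benzoyl)-5,7-bis[(2E)-3,7-dimethylocta-2,6-dien-1-yl]-4-methoxy-8,8-dimethyl-1-(3-methylbut-2-en-1-yl)bicyclo[3.3.1]non-3-ene-2,9-dione, via C3-lithio enol ether 39 (not isolated)
Conditions: LiTMP, THF, −78 °C; then 38, −78 → −40 °C
Reagents that add atoms: none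
Why: Vinylic deprotonation of the vinylogous ester at C3 and C-acylation with an acid chloride is the established way to place the C3 aroyl group on such enol ethers, and no other position can enolise because both bridgeheads are quaternary.

Step 20
Reactants: 40 3-(3,4-bis{[tert-butyl(dimethyl)silyl]oxy}benzoyl)-5,7-bis[(2E)-3,7-dimethylocta-2,6-dien-1-yl]-4-methoxy-8,8-dimethyl-1-(3-methylbut-2-en-1-yl)bicyclo[3.3.1]non-3-ene-2,9-dione
Product: 42 oblongifolin D, via bis-silyl triketone 41 (not isolated)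
Conditions: LiCl, DMSO, 120 °C; aq. HCl work-up; then HF·pyridine, pyridine/THF, 0 °C → rt
Reagents that add atoms: none
Why: Krapcho-type SN2 demethylation of the vinylogous methyl ester by chloride should free the triketone, and buffered fluoride then cleaves the two aryl silyl ethers under conditions mild enough to avoid cyclisation of the enol onto the prenyl groups.

**Compound list**

1 | 2-bromoprop-2-en-1-ol | OCC(Br)=C | starting material
2 | [(2-bromoprop-2-en-1-yl)oxy](tert-butyl)dimethylsilane | C=C(Br)CO[Si](C)(C)C(C)(C)C | intermediate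
3 | (4R)-4-benzyl-1,3-oxazolidin-2-one | O=C1N[C@H](Cc2ccccc2)CO1 | starting material
4 | 3-methylbut-2-enoyl chloride | CC(C)=CC(Cl)=O | starting material
5 | N-lithio-(4R)-4-benzyl-1,3-oxazolidin-2-one | [Li]N1[C@H](Cc2ccccc2)COC1=O | intermediate (not isolated)
6 | (4R)-4-benzyl-3-(3-methylbut-2-enoyl)-1,3-oxazolidin-2-one | CC(C)=CC(=O)N1[C@H](Cc2ccccc2)COC1=O | intermediate
7 | [3-(TBS-oxy)prop-1-en-2-yl]lithium | [Li]C(=C)CO[Si](C)(C)C(C)(C)C | intermediate (not isolated)
8 | bromo[3-(TBS-oxy)prop-1-en-2-yl]magnesium | Br[Mg]C(=C)CO[Si](C)(C)C(C)(C)C | intermediate (not isolated)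
9 | (4R)-4-benzyl-3-[4-({[tert-butyl(dimethyl)silyl]oxy}methyl)-3,3-dimethylpent-4-enoyl]-1,3-oxazolidin-2-one | CC(C)(CC(=O)N1[C@H](Cc2ccccc2)COC1=O)C(=C)CO[Si](C)(C)C(C)(C)C | intermediate
10 | acetaldehyde | CC=O | starting material
11 | (Z)-di-n-butylboron enolate of 9 | CCCCB(CCCC)O/C(N1[C@H](Cc2ccccc2)COC1=O)=C\C(C)(C)C(=C)CO[Si](C)(C)C(C)(C)C | intermediate (not isolated)
12 | (4R)-4-benzyl-3-[(2R,3S)-2-{3-[(TBS-oxy)methyl]-2-methylbut-3-en-2-yl}-3-hydroxybutanoyl]-1,3-oxazolidin-2-one | C[C@H](O)[C@H](C(=O)N1[C@H](Cc2ccccc2)COC1=O)C(C)(C)C(=C)CO[Si](C)(C)C(C)(C)C | intermediate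
13 | (2R,3S)-2-{3-[(TBS-oxy)methyl]-2-methylbut-3-en-2-yl}-3-hydroxybutaneperoxoic acid | C[C@H](O)[C@H](C(=O)OO)C(C)(C)C(=C)CO[Si](C)(C)C(C)(C)C | intermediate (not isolated)
14 | (2R,3S)-2-{3-[(TBS-oxy)methyl]-2-methylbut-3-en-2-yl}-3-hydroxybutanoic acid | C[C@H](O)[C@H](C(O)=O)C(C)(C)C(=C)CO[Si](C)(C)C(C)(C)C | intermediate
15 | methyl (2R,3S)-2-{3-[(TBS-oxy)methyl]-2-methylbut-3-en-2-yl}-3-hydroxybutanoate | C[C@H](O)[C@H](C(=O)OC)C(C)(C)C(=C)CO[Si](C)(C)C(C)(C)C | intermediate
16 | 1-bromo-3-methylbut-2-ene (prenyl bromide) | CC(C)=CCBr | starting material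
17 | dilithium alkoxide–enolate of 15 (chelated, O-lithium cis to the carbinol carbon) | C[C@H](O[Li])/C(=C(\O[Li])OC)C(C)(C)C(=C)CO[Si](C)(C)C(C)(C)C | intermediate (not isolated)
18 | methyl (2R,3S)-2-{3-[(TBS-oxy)methyl]-2-methylbut-3-en-2-yl}-3-hydroxy-2-(3-methylbut-2-en-1-yl)butanoate | COC(=O)[C@@](CC=C(C)C)([C@H](C)O)C(C)(C)C(=C)CO[Si](C)(C)C(C)(C)C | intermediate
19 | methyl (2R)-2-acetyl-4-[(TBS-oxy)methyl]-3,3-dimethyl-2-(3-methylbut-2-en-1-yl)pent-4-enoate | COC(=O)[C@@](CC=C(C)C)(C(C)=O)C(C)(C)C(=C)CO[Si](C)(C)C(C)(C)C | intermediate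
20 | methyl (2R)-2-acetyl-4-(bromomethyl)-3,3-dimethyl-2-(3-methylbut-2-en-1-yl)pent-4-enoate | COC(=O)[C@@](CC=C(C)C)(C(C)=O)C(C)(C)C(=C)CBr | intermediate
21 | methyl prop-2-en-1-yl propanedioate (allyl methyl malonate) | COC(=O)CC(=O)OCC=C | starting material
22 | (2E)-1-bromo-3,7-dimethylocta-2,6-diene (geranyl bromide) | CC(C)=CCC/C(C)=C/CBr | starting material
23 | 1-methyl 3-prop-2-en-1-yl 2-[(2E)-3,7-dimethylocta-2,6-dien-1-yl]propanedioate | COC(=O)C(C/C=C(\C)CCC=C(C)C)C(=O)OCC=C | intermediate
24 | sodium enolate of 23 | [Na+].COC(=O)[C-](C/C=C(\C)CCC=C(C)C)C(=O)OCC=C | intermediate (not isolated)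
25 | dimethyl (2R)-2-acetyl-6-[(allyloxy)carbonyl]-6-[(2E)-3,7-dimethylocta-2,6-dien-1-yl]-3,3-dimethyl-4-methylidene-2-(3-methylbut-2-en-1-yl)heptanedioate (C5 epimers) | COC(=O)[C@@](CC=C(C)C)(C(C)=O)C(C)(C)C(=C)CC(C/C=C(\C)CCC=C(C)C)(C(=O)OC)C(=O)OCC=C | intermediate
26 | malonic half-acid from 25 (6-carboxy in place of 6-allyloxycarbonyl) | COC(=O)[C@@](CC=C(C)C)(C(C)=O)C(C)(C)C(=C)CC(C/C=C(\C)CCC=C(C)C)(C(=O)OC)C(O)=O | intermediate (not isolated)
27 | dimethyl (2R)-2-acetyl-6-[(2E)-3,7-dimethylocta-2,6-dien-1-yl]-3,3-dimethyl-4-methylidene-2-(3-methylbut-2-en-1-yl)heptanedioate (acyclic keto diester, both C5 epimers) | COC(=O)[C@@](CC=C(C)C)(C(C)=O)C(C)(C)C(=C)CC(C/C=C(\C)CCC=C(C)C)C(=O)OC | intermediate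
28 | methyl 3-acetyl-1-[(2E)-3,7-dimethylocta-2,6-dien-1-yl]-4,4-dimethyl-5-methylidene-3-(3-methylbut-2-en-1-yl)-2-oxocyclohexane-1-carboxylate, ester cis to acetyl (ring A closed) | C=C1C[C@](C(=O)OC)(C/C=C(\C)CCC=C(C)C)C(=O)[C@@](CC=C(C)C)(C(C)=O)C1(C)C | intermediate (not isolated)
29 | 4-hydroxy-5-[(2E)-3,7-dimethylocta-2,6-dien-1-yl]-8,8-dimethyl-7-methylidene-1-(3-methylbut-2-en-1-yl)bicyclo[3.3.1]non-3-ene-2,9-dione (enol of the 2,4,9-trione; C1 and C5 as in the target) | C=C1C[C@]2(C/C=C(\C)CCC=C(C)C)C(=O)[C@@](CC=C(C)C)(C(=O)C=C2O)C1(C)C | intermediate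
30 | 4-methoxy analogue of 29 (methyl enol ether) | C=C1C[C@]2(C/C=C(\C)CCC=C(C)C)C(=O)[C@@](CC=C(C)C)(C(=O)C=C2OC)C1(C)C | intermediate
31 | 6-methylhept-5-en-1-yne | C#CCCC=C(C)C | starting material
32 | [(1E)-2,6-dimethylhepta-1,5-dien-1-yl]dimethylalumane | C[Al](C)/C=C(\C)CCC=C(C)C | intermediate (not isolated)
33 | (1E)-1-iodo-2,6-dimethylhepta-1,5-diene | I/C=C(\C)CCC=C(C)C | intermediate
34 | 9-alkyl-9-borabicyclo[3.3.1]nonane from 30 (boron on the former methylene carbon, C7 arm endo) | C1CCC2CCCC1B2C[C@H]3C[C@]4(C/C=C(\C)CCC=C(C)C)C(=O)[C@@](CC=C(C)C)(C(=O)C=C4OC)C3(C)C | intermediate (not isolated)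
35 | 5,7-bis[(2E)-3,7-dimethylocta-2,6-dien-1-yl]-4-methoxy-8,8-dimethyl-1-(3-methylbut-2-en-1-yl)bicyclo[3.3.1]non-3-ene-2,9-dione (C7 chain endo, cis to the C2–C4 bridge) | CC(C)=CCC/C(C)=C/C[C@H]1C[C@]2(C/C=C(\C)CCC=C(C)C)C(=O)[C@@](CC=C(C)C)(C(=O)C=C2OC)C1(C)C | intermediate
36 | 3,4-dihydroxybenzoic acid | OC(=O)c1ccc(O)c(O)c1 | starting material
37 | tert-butyl(dimethyl)silyl 3,4-bis{[tert-butyl(dimethyl)silyl]oxy}benzoate | CC(C)(C)[Si](C)(C)OC(=O)c1ccc(O[Si](C)(C)C(C)(C)C)c(O[Si](C)(C)C(C)(C)C)c1 | intermediate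
38 | 3,4-bis{[tert-butyl(dimethyl)silyl]oxy}benzoyl chloride | ClC(=O)c1ccc(O[Si](C)(C)C(C)(C)C)c(O[Si](C)(C)C(C)(C)C)c1 | intermediate
39 | 3-lithio derivative of 35 | CC(C)=CCC/C(C)=C/C[C@H]1C[C@]2(C/C=C(\C)CCC=C(C)C)C(=O)[C@@](CC=C(C)C)(C(=O)C([Li])=C2OC)C1(C)C | intermediate (not isolated)
40 | 3-(3,4-bis{[tert-butyl(dimethyl)silyl]oxy}benzoyl) derivative of 35 | CC(C)=CCC/C(C)=C/C[C@H]1C[C@]2(C/C=C(\C)CCC=C(C)C)C(=O)[C@@](CC=C(C)C)(C(=O)C(C(=O)c3ccc(O[Si](C)(C)C(C)(C)C)c(O[Si](C)(C)C(C)(C)C)c3)=C2OC)C1(C)C | intermediate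
41 | bis(tert-butyldimethylsilyl) ether of oblongifolin D (enol free) | CC(C)=CCC/C(C)=C/C[C@H]1C[C@]2(C/C=C(\C)CCC=C(C)C)C(=O)[C@@](CC=C(C)C)(C(=O)C(C(=O)c3ccc(O[Si](C)(C)C(C)(C)C)c(O[Si](C)(C)C(C)(C)C)c3)=C2O)C1(C)C | intermediate (not isolated)
42 | oblongifolin D | CC(C)=CCC/C(C)=C/C[C@H]1C[C@]2(C/C=C(\C)CCC=C(C)C)C(=O)[C@@](CC=C(C)C)(C(=O)C(C(=O)c3ccc(O)c(O)c3)=C2O)C1(C)C | target

**Step count and risks**

Total steps: 20. Longest linear sequence: 15 steps (1, 3–9, 11–14, 16, 19, 20). Steps 2, 10, 15, 17 and 18 make fragments.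

Steps most likely to fail:

1. Step 13 (carries the label). The Dieckmann closure gives a keto ester without an acidic hydrogen, so the first ring may reopen faster than the second one forms. Methoxide could then strip the acetyl group or open the C1–C9 bond, with loss of the C1 configuration. Fallback, setting out from 27 and returning at 29: the two closures would be run apart with known chemistry. LiHMDS (2.2 equiv, THF, −78 → −20 °C) forms the bis-enolate and closes ring A under kinetic conditions, where lithium methoxide should not reopen the hindered ketone. This gives 28 together with its C5 epimer, the trans keto ester F1, which is removed by chromatography. Pure 28 is then treated with KOt-Bu in THF, the known closure of a 2-acetyl-6-alkoxycarbonylcyclohexanone, to reach 29.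

2. Step 7. Deprotonation and C-alkylation at the carbon flanked by the quaternary C8 may be too slow, and retro-aldol fragmentation of the lithium aldolate may take over on warming. Fallback, setting out from 14 and returning at 18: the acid is condensed with pivalaldehyde (acid catalysis, water removal) to the cis-2-tert-butyl-1,3-dioxan-4-one F2. This is a cyclic mono-enolate precursor that cannot fragment and whose ring fixes the facial bias. LDA and then prenyl bromide should alkylate it trans to the ring methyl group, the same sense as in the open-chain chelate, to give F3. NaOMe in MeOH at 0 °C then opens the acetal lactone to the methyl ester 18.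

3. Step 16. The dialkylborane may also attack the trisubstituted alkenes or reduce the C9 or vinylogous ester carbonyl, and transmetalation of the β-branched alkylborane may be slow enough for protodeboronation to compete. Fallback, setting out from 30 and returning at 35: hydroboration with pinacolborane catalysed by Rh(PPh3)3Cl proceeds through a metal hydride that tolerates ketones and prefers the 1,1-disubstituted alkene. It should deliver hydrogen to the same exo face and give the isolable pinacol boronate F4. KHF2 converts F4 into the potassium trifluoroborate F5, and Suzuki–Miyaura coupling of F5 with 33 (Pd(dppf)Cl2, Cs2CO3, toluene/H2O, 80 °C) gives 35.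

**Further compounds**

F1 | step 13 | C5 epimer of 28 (ester trans to acetyl) | C=C1C[C@@](C(=O)OC)(C/C=C(\C)CCC=C(C)C)C(=O)[C@@](CC=C(C)C)(C(C)=O)C1(C)C
F2 | step 7 | (2S,5R,6S)-2-tert-butyl-5-{3-[(TBS-oxy)methyl]-2-methylbut-3-en-2-yl}-6-methyl-1,3-dioxan-4-one | C[C@@H]1O[C@H](C(C)(C)C)OC(=O)[C@@H]1C(C)(C)C(=C)CO[Si](C)(C)C(C)(C)C
F3 | step 7 | (2S,5R,6S)-2-tert-butyl-5-{3-[(TBS-oxy)methyl]-2-methylbut-3-en-2-yl}-6-methyl-5-(3-methylbut-2-en-1-yl)-1,3-dioxan-4-one | C[C@@H]1O[C@H](C(C)(C)C)OC(=O)[C@]1(CC=C(C)C)C(C)(C)C(=C)CO[Si](C)(C)C(C)(C)C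
F4 | step 16 | pinacol boronate from 30 (boron on the former methylene carbon, C7 arm endo) | CC1(C)OB(C[C@H]2C[C@]3(C/C=C(\C)CCC=C(C)C)C(=O)[C@@](CC=C(C)C)(C(=O)C=C3OC)C2(C)C)OC1(C)C
F5 | step 16 | potassium trifluoroborate from F4 | [K+].F[B-](F)(F)C[C@H]1C[C@]2(C/C=C(\C)CCC=C(C)C)C(=O)[C@@](CC=C(C)C)(C(=O)C=C2OC)C1(C)C
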